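**Retrosynthetic overview**
- Last bond: C4=C5, by ene–diene cross-metathesis of a C4–C17 alkene (bicyclic ketal already in place) with an N-naphthoquinonyl (2Z,4E)-2-methylhexa-2,4-dienamide.
- Key bond: C13–C14, by adding a ketal-masked methyl-ketone homoenolate (3-oxobutyl d3 Grignard) to the C13 lactol; acid work-up in the same flask closes the oxolane and then the 1,3-dioxane ring of the 2,8-dioxabicyclo[3.2.1]octane.
- C6–C7 by crotylboration; the C8–C12 stereopentad in one step by two-directional double C–H crotylation of 2-methylpropane-1,3-diol; the two ends are told apart by lactol ring strain.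
- Naphthoquinone: the benzenoid ring is built by Diels–Alder reaction of a 3-oxoglutarate-derived bis(silyloxy)diene onto 2,6-dibromobenzoquinone; the remaining Br becomes N3, then NH2, then the amide.
- Ring order: temporary oxane lactols; benzenoid ring of the naphthoquinone; oxolane then 1,3-dioxane of the ketal (one flask).

Assumption: target side-chain numbering (C1 amide carbonyl to C17 ketal methyl) is used for all fragments, and the named antipodes of SEGPHOS and TRIP are taken to give the drawn sense of induction (otherwise the mirror-image ligand is used).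

**Route**

Step 1
Reactants: 1 2-methylpropane-1,3-diol; 2 but-3-en-2-yl acetate (racemic)
Product: 3 (3R,4R,6R,7R)-3,5,7-trimethylnona-1,8-diene-4,6-diol (pseudo-C2-symmetric; carbons C7–C13)
Conditions: 2 (4 equiv), [Ir(cod)Cl]2 (5 mol %), (R)-SEGPHOS (10 mol %), 4-cyano-3-nitrobenzoic acid (20 mol %), Cs2CO3 (40 mol %), THF, 70 °C
Reagents that add atoms: none
Why: Krische-type iridium-catalysed transfer-hydrogenative double C–H crotylation: each CH2OH is dehydrogenated in situ and the aldehyde is captured by the (E)-σ-crotyliridium species through a closed chair transition state, so both methyl/carbinol pairs are anti and both carbinols get the same catalyst-controlled configuration, which sets C8, C9, C11 and C12 (C10 becomes stereogenic when the arms are differentiated in step 3).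

Step 2
Reactants: 3 (3R,4R,6R,7R)-3,5,7-trimethylnona-1,8-diene-4,6-diol
Product: 4 4,8,9-trimethyl-2,6-dioxabicyclo[3.3.1]nonane-3,7-diol (bis-lactol form of the C7/C13 dialdehyde; anomers; C8–C12 as in 3)
Conditions: O3, CH2Cl2–MeOH, −78 °C; then PPh3, −78 → 23 °C
Reagents that add atoms: ozone, [O-][O+]=O
Why: Ozonolysis with reductive work-up cleaves both vinyl groups, and each aldehyde is trapped by its δ-hydroxyl as a six-membered lactol, so the dialdehyde is handled without protecting groups and without touching the stereocentres.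

Step 3
Reactants: 4 bis-lactol; 5 (E)-crotylboronic acid pinacol ester
Product: 6 C4–C13 lactol triol, 6-[(2R,3S,4S)-3-hydroxy-4-methylhex-5-en-2-yl]-3,5-dimethyloxane-2,4-diol (O9–C13 lactol kept; C6–C12 configured as in the target; anomers)
Conditions: 5 (1.2 equiv), (S)-TRIP [3,3′-bis(2,4,6-triisopropylphenyl)-BINOL hydrogen phosphate] (5 mol %), 4 Å MS, toluene, 0 °C; aq. NaHCO3
Reagents that add atoms: none
Why: Brønsted-acid-catalysed crotylboration of a lactol through a Zimmerman–Traxler chair (E-boronate gives 6,7-anti): the O11–C7 lactol is all-cis substituted and cannot sit in a chair without a syn-diaxial pair, whereas the O9–C13 lactol has only one axial methyl, so the open aldehyde is found at C7, and Felkin–Anh attack reinforced by the chiral phosphoric acid sets 7,8-syn.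

Step 4
Reactants: 6 C4–C13 lactol triol
Product: 8 lactol 6 with O7 and O11 as triethylsilyl ethers and the anomeric OH free, via tris(triethylsilyl) ether 7 (not isolated)
Conditions: Et3SiOTf (3.5 equiv), 2,6-lutidine, CH2Cl2, −78 → 0 °C; then Bu4NF–AcOH (1:1, 1.1 equiv), THF, −20 °C
Reagents that add atoms: triethylsilyl trifluoromethanesulfonate, CC[Si](CC)(CC)OS(=O)(=O)C(F)(F)F
Why: Silyl ether formation on all three hydroxyls and chemoselective fluoride cleavage of the anomeric silyl acetal (the lactolate is by far the best leaving group) leave O7 and O11 as non-chelating silyl ethers, which the next step needs.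

Step 5 (key step)
Reactants: 8 bis(triethylsilyl) lactol; 9 2-(2-bromoethyl)-2-methyl-1,3-dioxolane
Product: 12 (3S,4S,5R,6R,7R)-7-[(1S,3S,4R,5S)-1,4-dimethyl-2,8-dioxabicyclo[3.2.1]octan-3-yl]-3,5-dimethyloct-1-ene-4,6-diol, via Grignard reagent 10 (not isolated), via homoaldol adduct 11 (not isolated)
Conditions: 9 (3 equiv), Mg, THF, 25 °C; then 8, THF, −40 → 0 °C; then 1 M HCl, THF–MeOH, 23 °C
Reagents that add atoms: none
Why: Homoenolate (d3) addition and ketalisation cascade: the β-carbon of the masked methyl ketone is the nucleophile and attacks the aldehyde released from the magnesium lactolate; Felkin–Anh attack and the 1,3-anti preference of the non-chelating β-silyloxy group act in the same sense to set C13 (12,13-syn, 11,13-anti), and the acid then removes both silyl groups and the dioxolane so that O13 and O11 close the thermodynamically favoured bicyclic ketal, which fixes C16.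

Step 6
Reactants: 13 di-tert-butyl 3-oxopentanedioate
Product: 14 di-tert-butyl 2-methyl-3-oxopentanedioate
Conditions: MeI (1.05 equiv), K2CO3, acetone, 23 °C
Reagents that add atoms: iodomethane, CI
Why: C-alkylation (SN2) of the doubly activated β-keto ester enolate with one equivalent of iodomethane places the future aromatic methyl group; no stereocentre is kept.

Step 7
Reactants: 14 di-tert-butyl 2-methyl-3-oxopentanedioate
Product: 16 tert-butyl 5-tert-butoxy-4-methyl-3,5-bis(trimethylsilyloxy)penta-2,4-dienoate (double-bond isomers), via monosilyl enol ether 15 (not isolated)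
Conditions: Me3SiCl, Et3N, ZnCl2 (cat.), Et2O, 23 °C; filter, concentrate; then LiN(iPr)2, THF, −78 °C; Me3SiCl
Reagents that add atoms: chlorotrimethylsilane, C[Si](C)(C)Cl
Why: Two-stage Chan/Brassard-type diene synthesis: the ketone is silylated towards the unsubstituted CH2 (less hindered enol), and LiN(iPr)2 then removes the C2 proton next to the other ester, so the lithium sits on that ester oxygen and kinetic O-silylation gives the ketene acetal on the methyl-bearing terminus.

Step 8
Reactants: 16 bis(silyloxy)diene; 17 2,6-dibromo-1,4-benzoquinone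
Product: 19 tert-butyl 6-bromo-2,4-dihydroxy-3-methyl-5,8-dioxo-5,8-dihydronaphthalene-1-carboxylate, via bis(trimethylsilyl) ether 18 (not isolated)
Conditions: 16 (1.5 equiv), CH2Cl2, −40 → 23 °C; SiO2; then 1 M HCl (cat.), THF, 23 °C
Reagents that add atoms: none
Why: Regioselective Diels–Alder reaction of a Brassard-type diene with a haloquinone, followed by loss of HBr and tert-butanol: the bromine steers the ketene acetal carbon onto the brominated carbon, so the new hydroxyl ends up peri to the carbonyl flanked by the remaining bromine, and acid removes the silyl groups.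

Step 9
Reactants: 19 bromonaphthoquinone ester
Product: 21 tert-butyl 6-amino-2,4-dihydroxy-3-methyl-5,8-dioxo-5,8-dihydronaphthalene-1-carboxylate, via azidoquinone 20 (not isolated)
Conditions: NaN3 (1.5 equiv), THF–H2O, 0 → 23 °C; then Na2S2O4 (aq), 23 °C; air
Reagents that add atoms: sodium azide, [Na+].[N-]=[N+]=[N-]
Why: Addition–elimination of azide at the bromine-bearing quinone carbon, then dithionite reduction to the azidohydroquinone, which passes its two hydrogens to the azide with loss of N2 (Fieser-type internal redox), puts the amino group exactly where the bromine was.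

Step 10
Reactants: 22 (E)-but-2-enal; 23 ethyl 2-[bis(2,2,2-trifluoroethoxy)phosphoryl]propanoate
Product: 24 ethyl (2Z,4E)-2-methylhexa-2,4-dienoate
Conditions: KN(SiMe3)2, 18-crown-6, THF, −78 °C
Reagents that add atoms: none
Why: Still–Gennari modification of the Horner–Wadsworth–Emmons olefination: the electron-poor phosphonate with a dissociated potassium counter-ion eliminates from the kinetic adduct and gives the (2Z)-trisubstituted alkene, while the (4E) bond of the aldehyde is retained.

Step 11
Reactants: 24 ethyl (2Z,4E)-2-methylhexa-2,4-dienoate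
Product: 25 (2Z,4E)-2-methylhexa-2,4-dienoic acid
Conditions: LiOH, THF–MeOH–H2O, 23 °C; then 1 M HCl
Reagents that add atoms: lithium hydroxide, [Li+].[OH-]
Why: Ester saponification (BAc2) under mild conditions that do not isomerise the (2Z,4E)-diene.

Step 12
Reactants: 25 (2Z,4E)-2-methylhexa-2,4-dienoic acid; 21 aminonaphthoquinone ester
Product: 27 tert-butyl 2,4-dihydroxy-3-methyl-6-{[(2Z,4E)-2-methylhexa-2,4-dienoyl]amino}-5,8-dioxo-5,8-dihydronaphthalene-1-carboxylate, via acid chloride 26 (not isolated)
Conditions: 25, Me2C=C(Cl)NMe2, CH2Cl2, 0 °C; separately 21, NaH (3.3 equiv), THF, 0 °C; combine, −20 → 0 °C; aq. HCl work-up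
Reagents that add atoms: none
Why: N-acylation through a polyanion: neutral acid chloride formation with the Ghosez reagent avoids Z/E isomerisation, and in the trisodium salt of 21 the last-formed, most basic nitrogen anion is acylated first, so one equivalent of acid chloride gives the amide without O-acylation of the hydrogen-bonded phenols.

Step 13
Reactants: 27 amide tert-butyl ester
Product: 28 2,4-dihydroxy-3-methyl-6-{[(2Z,4E)-2-methylhexa-2,4-dienoyl]amino}-5,8-dioxo-5,8-dihydronaphthalene-1-carboxylic acid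
Conditions: CF3CO2H–CH2Cl2 (1:4), 0 → 23 °C
Reagents that add atoms: none
Why: Acidolysis of the tert-butyl ester (E1, loss of isobutene) frees the carboxylic acid without touching the amide, the quinone or the diene.

Step 14
Reactants: 12 ketal diol alkene; 28 dienamide acid
Product: 29 rifsaliniketal
Conditions: 28 (1.5 equiv), second-generation Hoveyda–Grubbs catalyst RuCl2(H2IMes)(=CH–C6H4-2-OiPr) (10 mol %), CH2Cl2, 40 °C
Reagents that add atoms: none
Why: Ene–diene cross-metathesis: the ruthenium alkylidene formed from the terminal alkene of 12 reacts only at the disubstituted γ,δ-alkene of 28 (the trisubstituted, electron-poor 2Z alkene is inert), propene is lost, and the new conjugated C4=C5 bond forms as the E isomer under thermodynamic control.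

**Compound list**
1 | 2-methylpropane-1,3-diol | CC(CO)CO | starting material
2 | but-3-en-2-yl acetate (racemic) | CC(OC(C)=O)C=C | starting material
3 | (3R,4R,6R,7R)-3,5,7-trimethylnona-1,8-diene-4,6-diol | C=C[C@@H](C)[C@@H](O)C(C)[C@H](O)[C@H](C)C=C | intermediate
4 | 4,8,9-trimethyl-2,6-dioxabicyclo[3.3.1]nonane-3,7-diol (bis-lactol, anomers) | OC1O[C@H]([C@H](C)C(O)O2)C(C)[C@H]2[C@@H]1C | intermediate
5 | (E)-crotylboronic acid pinacol ester | C/C=C/CB1OC(C)(C)C(C)(C)O1 | starting material
6 | 6-[(2R,3S,4S)-3-hydroxy-4-methylhex-5-en-2-yl]-3,5-dimethyloxane-2,4-diol (C4–C13 lactol triol, anomers) | C=C[C@H](C)[C@H](O)[C@@H](C)[C@H]1OC(O)[C@@H](C)[C@@H](O)[C@@H]1C | intermediate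
7 | tris(triethylsilyl) ether of 6 (O7, O11, anomeric O) | C=C[C@H](C)[C@H](O[Si](CC)(CC)CC)[C@@H](C)[C@H]1OC(O[Si](CC)(CC)CC)[C@@H](C)[C@@H](O[Si](CC)(CC)CC)[C@@H]1C | intermediate
8 | O7,O11-bis(triethylsilyl) ether of lactol 6 (anomeric OH free) | C=C[C@H](C)[C@H](O[Si](CC)(CC)CC)[C@@H](C)[C@H]1OC(O)[C@@H](C)[C@@H](O[Si](CC)(CC)CC)[C@@H]1C | intermediate
9 | 2-(2-bromoethyl)-2-methyl-1,3-dioxolane | CC1(CCBr)OCCO1 | starting material
10 | [2-(2-methyl-1,3-dioxolan-2-yl)ethyl]magnesium bromide | CC1(CC[Mg]Br)OCCO1 | intermediate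
11 | open-chain C13 adduct (O7,O11 silylated; C9-OH and C13-OH free; C16 as dioxolane; shown protonated) | C=C[C@H](C)[C@H](O[Si](CC)(CC)CC)[C@@H](C)[C@@H](O)[C@@H](C)[C@H](O[Si](CC)(CC)CC)[C@H](C)[C@@H](O)CCC1(C)OCCO1 | intermediate
12 | (3S,4S,5R,6R,7R)-7-[(1S,3S,4R,5S)-1,4-dimethyl-2,8-dioxabicyclo[3.2.1]octan-3-yl]-3,5-dimethyloct-1-ene-4,6-diol | C=C[C@H](C)[C@H](O)[C@@H](C)[C@@H](O)[C@@H](C)[C@@H]1O[C@@]2(C)CC[C@H](O2)[C@H]1C | intermediate
13 | di-tert-butyl 3-oxopentanedioate | CC(C)(C)OC(=O)CC(=O)CC(=O)OC(C)(C)C | starting material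
14 | di-tert-butyl 2-methyl-3-oxopentanedioate | CC(C(=O)OC(C)(C)C)C(=O)CC(=O)OC(C)(C)C | intermediate
15 | di-tert-butyl 2-methyl-3-(trimethylsilyloxy)pent-3-enedioate (E/Z mixture) | CC(C(=O)OC(C)(C)C)C(O[Si](C)(C)C)=CC(=O)OC(C)(C)C | intermediate
16 | tert-butyl 5-tert-butoxy-4-methyl-3,5-bis(trimethylsilyloxy)penta-2,4-dienoate (double-bond isomers) | CC(=C(OC(C)(C)C)O[Si](C)(C)C)C(O[Si](C)(C)C)=CC(=O)OC(C)(C)C | intermediate
17 | 2,6-dibromo-1,4-benzoquinone | O=C1C=C(Br)C(=O)C(Br)=C1 | starting material
18 | bis(trimethylsilyl) ether of 19 | O=C1C=C(Br)C(=O)c2c(O[Si](C)(C)C)c(C)c(O[Si](C)(C)C)c(C(=O)OC(C)(C)C)c12 | intermediate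
19 | tert-butyl 6-bromo-2,4-dihydroxy-3-methyl-5,8-dioxo-5,8-dihydronaphthalene-1-carboxylate | O=C1C=C(Br)C(=O)c2c(O)c(C)c(O)c(C(=O)OC(C)(C)C)c12 | intermediate
20 | tert-butyl 6-azido-2,4-dihydroxy-3-methyl-5,8-dioxo-5,8-dihydronaphthalene-1-carboxylate | [N-]=[N+]=NC1=CC(=O)c2c(C(=O)OC(C)(C)C)c(O)c(C)c(O)c2C1=O | intermediate
21 | tert-butyl 6-amino-2,4-dihydroxy-3-methyl-5,8-dioxo-5,8-dihydronaphthalene-1-carboxylate | NC1=CC(=O)c2c(C(=O)OC(C)(C)C)c(O)c(C)c(O)c2C1=O | intermediate
22 | (E)-but-2-enal | C/C=C/C=O | starting material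
23 | ethyl 2-[bis(2,2,2-trifluoroethoxy)phosphoryl]propanoate | CCOC(=O)C(C)P(=O)(OCC(F)(F)F)OCC(F)(F)F | starting material
24 | ethyl (2Z,4E)-2-methylhexa-2,4-dienoate | C/C=C/C=C(/C)C(=O)OCC | intermediate
25 | (2Z,4E)-2-methylhexa-2,4-dienoic acid | C/C=C/C=C(/C)C(=O)O | intermediate
26 | (2Z,4E)-2-methylhexa-2,4-dienoyl chloride | C/C=C/C=C(/C)C(Cl)=O | intermediate
27 | tert-butyl 2,4-dihydroxy-3-methyl-6-{[(2Z,4E)-2-methylhexa-2,4-dienoyl]amino}-5,8-dioxo-5,8-dihydronaphthalene-1-carboxylate | C/C=C/C=C(/C)C(=O)NC1=CC(=O)c2c(C(=O)OC(C)(C)C)c(O)c(C)c(O)c2C1=O | intermediate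
28 | 2,4-dihydroxy-3-methyl-6-{[(2Z,4E)-2-methylhexa-2,4-dienoyl]amino}-5,8-dioxo-5,8-dihydronaphthalene-1-carboxylic acid | C/C=C/C=C(/C)C(=O)NC1=CC(=O)c2c(C(=O)O)c(O)c(C)c(O)c2C1=O | intermediate
29 | rifsaliniketal, 6-{[(2Z,4E,6S,7S,8R,9R,10R)-10-[(1S,3S,4R,5S)-1,4-dimethyl-2,8-dioxabicyclo[3.2.1]octan-3-yl]-7,9-dihydroxy-2,6,8-trimethylundeca-2,4-dienoyl]amino}-2,4-dihydroxy-3-methyl-5,8-dioxo-5,8-dihydronaphthalene-1-carboxylic acid | C/C(=C/C=C/[C@H](C)[C@H](O)[C@@H](C)[C@@H](O)[C@@H](C)[C@@H]1O[C@@]2(C)CC[C@H](O2)[C@H]1C)C(=O)NC1=CC(=O)c2c(C(=O)O)c(O)c(C)c(O)c2C1=O | target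

**Step count**
Total: 14 steps. Longest linear sequence: 7 steps (6, 7, 8, 9, 12, 13, 14, from 13); the polyketide arm is 6 steps (1–5, 14).

**Three steps most likely to fail, with fallbacks**

Step 3 (which lactol opens, and how fast). If the bis-lactol reacts at both ends or too slowly, the ends are differentiated with a protecting group instead of ring strain. The fallback sets out from 3 and comes back at 8. Monosilylation of 3 (Et3SiCl, imidazole, 1 equiv; the other regioisomer and the bis-ether are desilylated and recycled) gives the O11 mono(triethylsilyl) ether of 3 F1. Ozonolysis then leaves C7 as a true free aldehyde, because O11 is blocked, while O9 closes on C13, giving the aldehyde lactol F2. Crotylboration with 5 and (S)-TRIP at −30 °C on this free aldehyde gives the O11-silylated crotyl adduct F3. Silylation of O7 and the anomeric oxygen gives 7, and the fluoride step of step 4 returns 8.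

Step 5 (diastereoselectivity at C13 in the Grignard addition). If the Felkin preference is too low, C13 is set by a hydroxyl-directed reduction instead of by the addition. The fallback sets out from 6 and comes back at 12. Lactol 6 is oxidised chemoselectively (TEMPO, PhI(OAc)2) to the δ-lactone of 6 F4. The same Grignard reagent 10 (3.2 equiv, −78 °C) adds once to the lactone carbonyl and gives the C13 ketone with the C16 dioxolane F5 (handled as its hemiketal). Me4NBH(OAc)3 in MeCN–AcOH at −30 °C delivers hydride from the boron bound to the C11 hydroxyl (Evans–Saksena reduction) and gives the 11,13-anti tetraol dioxolane F6. 1 M HCl then closes the ketal to 12. The C13–C14 bond is still made by the homoenolate reagent.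

Step 8 (regiochemistry of diene formation in step 7 and of the cycloaddition with an ester-terminated diene). If the silyl ketene acetal forms on the wrong ester or the diene is too unreactive, a diene with a preformed ketene acetal is used. The fallback sets out from 17 and comes back at 19. tert-Butyl hydrogen malonate, activated with Me2C=C(Cl)NMe2, acylates 1,1-dimethoxyprop-1-ene (Et3N) to give tert-butyl 5,5-dimethoxy-4-methyl-3-oxopent-4-enoate F7. Its only enolisable position is silylated (Me3SiOTf, Et3N) to give tert-butyl 5,5-dimethoxy-4-methyl-3-(trimethylsilyloxy)penta-2,4-dienoate F8. Diels–Alder reaction with 17 and aromatisation give tert-butyl 6-bromo-2-hydroxy-4-methoxy-3-methyl-5,8-dioxo-5,8-dihydronaphthalene-1-carboxylate F9. Chelation-assisted cleavage of the peri methyl ether with MgI2 (toluene–Et2O, 50 °C) gives 19.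

**Further compounds**
F1 | step 3 | O11 mono(triethylsilyl) ether of 3 | C=C[C@@H](C)[C@@H](O)[C@@H](C)[C@H](O[Si](CC)(CC)CC)[C@H](C)C=C
F2 | step 3 | C7 aldehyde with O9–C13 lactol and O11 triethylsilyl ether | O=C[C@@H](C)[C@H]1OC(O)[C@@H](C)[C@@H](O[Si](CC)(CC)CC)[C@@H]1C
F3 | step 3 | lactol 6 carrying the O11 triethylsilyl ether | C=C[C@H](C)[C@H](O)[C@@H](C)[C@H]1OC(O)[C@@H](C)[C@@H](O[Si](CC)(CC)CC)[C@@H]1C
F4 | step 5 | δ-lactone of 6 (C13 carbonyl, O9 ring oxygen) | C=C[C@H](C)[C@H](O)[C@@H](C)[C@H]1OC(=O)[C@@H](C)[C@@H](O)[C@@H]1C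
F5 | step 5 | C13 ketone with C16 dioxolane (open form of the hemiketal) | C=C[C@H](C)[C@H](O)[C@@H](C)[C@@H](O)[C@@H](C)[C@H](O)[C@H](C)C(=O)CCC1(C)OCCO1
F6 | step 5 | 11,13-anti tetraol with C16 dioxolane | C=C[C@H](C)[C@H](O)[C@@H](C)[C@@H](O)[C@@H](C)[C@H](O)[C@H](C)[C@@H](O)CCC1(C)OCCO1
F7 | step 8 | tert-butyl 5,5-dimethoxy-4-methyl-3-oxopent-4-enoate | CC(C)(C)OC(=O)CC(=O)C(C)=C(OC)OC
F8 | step 8 | tert-butyl 5,5-dimethoxy-4-methyl-3-(trimethylsilyloxy)penta-2,4-dienoate | CC(C)(C)OC(=O)C=C(O[Si](C)(C)C)C(C)=C(OC)OC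
F9 | step 8 | tert-butyl 6-bromo-2-hydroxy-4-methoxy-3-methyl-5,8-dioxo-5,8-dihydronaphthalene-1-carboxylate | COc1c(C)c(O)c(C(=O)OC(C)(C)C)c2C(=O)C=C(Br)C(=O)c12
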